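The constants come first, since you asked for a quick number on the north flask and I can read two of them from its readings.

- north: substrate 0.86 M; coupling partner 0.70 equiv; capture agent 0.0172 M; free catalyst 2 mol%; the very flask that is asked about, followed so far
- flask: substrate 0.86 M; coupling partner 0.700 equiv; capture agent 0.0172 M; free catalyst 2 mol%; time 30 min

north run (percent of the substrate charged): time / min: target / % = 2.50: 18.6; 8.00: 41.4; 15.0: 40.2; 20.0: 36.4; 30.0: 29.7

(scatter of a reading: 0.5 percentage points)

- target taken out counts as made
- additions bring no volume worth counting

- beta: at 30 min take out 90% of the target then present, then wait 10 min
- delta: at 30 min add coupling partner, 50.0% of the amount charged, then wait 10 min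
- theta: change nothing and wait 10 min more
- gamma: at 30 min add free catalyst, 100% of the amount charged, then wait 10 min

- target, in percent of the substrate first charged, at 30 min
- the remedy with the largest gain of target, or "none" below 2 percentage points (beta / delta / theta / gamma / none)
- target present, with what was taken out counted in, in percent of the substrate first charged, after delta
- target present, with what was taken out counted in, in percent of the substrate first charged, after gamma

After the peak the target falls first-order, so I take the decay constant from the later readings and use the area under the curve to add back what decay has taken:

k = ln(target at 15.0 min / target at 30.0 min) / elapsed time = 0.0202 /min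

lost to decay = k × area = 20.1%

target made = 29.7% + lost = 49.8%

Y = target made / partner charged = 0.711

I call Y the yield on partner: target made per equivalent of coupling partner charged. The readings can't tell me why formation stops, but my bet is on the partner, not the catalyst. If so, added partner pays at this yield, and the crossing lies where new target overtakes what decay takes during the wait:

new target = Y × 50.0% × 0.700 equiv = 24.9%

decay in 10 min = 5.43%

New target is more than the decay, so I put my money on delta, at about 49.2%.

Your hunch, the forecast, differs. It reads 29.7% now, picks beta, and gives 24.3% after delta and 24.8% after gamma, holding that “extra partner does nothing on dead catalyst”.

The north flask gives 29.8% now and 24.2% after gamma. Delta is the best remedy, reaching 46.2%, a gain of 16 percentage points.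

    substrate + free catalyst ⇌ catalyst intermediate A (K = 0.840 /M, k = 102 /M/min)
    catalyst intermediate A → catalyst intermediate B (k = 12.9 /min)
    coupling partner + catalyst intermediate B → catalyst intermediate C (k = 159 /M/min)
    catalyst intermediate C ⇌ catalyst intermediate D (K = 8.36, k = 112 /min)
    catalyst intermediate D ⇌ free catalyst + target (K = 0.708 M, k = 449 /min)
    coupling partner → decomposed reagent (k = 0.0739 /min)
    catalyst intermediate C + capture agent → trapped intermediate (k = 7.24 /M/min)
    target → over-reaction product (k = 0.0209 /min)

At 30.0 min the north flask holds 0% of its coupling partner, the limiting reagent, with 46.7% of the substrate still free. Part of delta's gain is due to the step from coupling partner to decomposed reagent: the north flask run without that step gains 6.7 points from delta against 16 points. Delta ends 22 points above gamma, where the yield on partner promised 24.9%. Carried to the neighbouring flask with 1.20 equiv of coupling partner, that yield promises 85.4% made; at 30.0 min that flask holds 71.7% as target and over-reaction product together, 43.8% of it target.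

The data are simulated with made-up constants; scatter was added.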